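Readings and results come from a simulation for substances that don't exist; the scatter is artificial.

If the 4 sites of the complex took incoming ligand blindly, the reacted part would follow from the charge; that was the zero I set against your hunch that twice the ligand finishes the starting complex.

the same everywhere: starting complex 0.050 M
- winter: incoming ligand 0.055 M (fed, over 80 s); leaving ligand 0.075 M; run made earlier
- gamma: incoming ligand 0.0550 M (fed, over 80 s); leaving ligand 0.0500 M; time 10 min
- zeta: incoming ligand 0.110 M (fed, over 80 s); leaving ligand 0.0500 M; time 10 min

winter run (percent of the starting complex charged)

| time / min | starting complex / % | complex with two exchanged / % |
|---|---|---|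
| 0.833 | 45 | 2 |
| 1.50 | 30 | 10 |
| 2.50 | 22 | 7 |
| 3.00 | 21 | 11 |
| 4.00 | 19 | 10 |
| 5.00 | 19 | 6 |
| 6.00 | 19 | 11 |

(scatter of a reading: 2 percentage points)

- amounts and yields of leaving ligand count idle adduct too
- what was read earlier has a scatter of 2 percentage points, one standard deviation
- steps thought possible: starting complex + incoming ligand -> leaving ligand + complex with one exchanged; complex with one exchanged + incoming ligand -> leaving ligand + complex with two exchanged; complex with two exchanged + incoming ligand -> leaving ligand + complex with three exchanged; complex with three exchanged + incoming ligand -> leaving ligand + complex with four exchanged; leaving ligand + starting complex <-> idle adduct; incoming ligand -> decomposition product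
- what has gone from starting complex into another species counts as reacted, even if it can come back
- no earlier run changes the charge of incoming ligand; that part of a forecast is a guess
- no earlier run changes the charge of leaving ligand; that part of a forecast is a guess

- part of the starting complex that has reacted at the end, gamma
- part of the starting complex that has reacted at the end, zeta
- what raising the concentration of incoming ligand from its lowest to its highest value here does to the part of the starting complex that has reacted (changes below 5 percentage points count as none) (it falls / it rises / no change)

1. I defined the site fill as the incoming ligand charged per site, its charge over 4 times the starting complex charged. Winter and gamma had 27.5%; zeta had 55.0%.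

2. A complex stays unreacted while its sites stay empty, so the zero is one minus the empty fraction to the power 4. That gave 72.4% for gamma and 95.9% for zeta.

3. Winter read 19% starting complex at 6.00 min, so 81.0% had reacted. That stood 8.6 percentage points above the zero, with a scatter of 2 points.

4. Gamma had less leaving ligand than winter, which no run had tested, so I placed it midway, at 76.7%. Zeta's charge was untested too, so I stayed on the zero, 95.9%, and expected a rise.

The forecast gave 80% for gamma, 97% for zeta and "it rises", calling zeta “an extrapolation”. The flasks gave 78.4% for gamma and 91.9% for zeta: it rises, by 14 points.

    starting complex + incoming ligand → leaving ligand + complex with one exchanged (k = 32.8 /M/min)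
    complex with one exchanged + incoming ligand → leaving ligand + complex with two exchanged (k = 21.3 /M/min)
    complex with two exchanged + incoming ligand → leaving ligand + complex with three exchanged (k = 76.7 /M/min)
    complex with three exchanged + incoming ligand → leaving ligand + complex with four exchanged (k = 47.1 /M/min)
    leaving ligand + starting complex ⇌ idle adduct, settled at all times (K = 8.23 /M)
    incoming ligand → decomposition product (k = 1.65 × 10⁻⁴ /min)

Gamma stood 6 points above the zero, zeta 4 points below it. The difference in ligand charge is the main reason for the rise: with zeta's extra ligand taken away, down to gamma's charge, zeta's 91.9% reacted falls to 78.4%. Zeta's ligand went further down the chain than blind filling, with 34.4% complex with four exchanged at 10.0 min against 9.15%.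

On a neighbour flask, zeta with 0.28 M incoming ligand, the fill is 140%, so the sites fill and 28.6% of the ligand stays over. The flask gave >99.9% reacted and 28.5% ligand left at 10.0 min.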